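**Retrosynthetic overview**

1. Feature: in the central 1,4-benzoquinone ring, the acyloxy-bearing carbons C2 and C5 lie β to the C4 and C1 carbonyls (O–C2=C3–C4=O and O–C5=C6–C1=O). Each ring C–O bond therefore belongs to a vinylogous carboxylic acid derivative and can be traced back to a C–Br bond.
2. Last disconnection: the two acyl–O bonds of these vinylogous anhydrides. This gives atromentin (outer phenols masked as TBS ethers) and two copies of the (2Z,4S,5S)-4,5-epoxyhex-2-enoyl unit.
3. Key disconnection: both ring C–O bonds of atromentin, made by twofold addition–elimination of hydroxide on 2,5-dibromo-3,6-bis(4-acetoxyphenyl)-1,4-benzoquinone. That quinone comes from a double Suzuki coupling, acetylation, oxidative demethylation and bromination.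
4. Side chain: Sharpless epoxidation of (E)-but-2-en-1-ol sets both stereocentres. Oxidation and Still–Gennari olefination set the Z-alkene, and anhydrous ester cleavage gives the potassium carboxylate.
5. Ring order: the three six-membered rings are bought as arenes and none is built. The only rings formed are the two oxiranes (one reaction, product used twice), made before the fragments are joined.

Key step: step 5

Assumption: (E)-but-2-en-1-ol is used geometrically pure, since any Z-isomer would give the cis-oxirane. Because two copies of the side chain are attached, residual antipode should end mainly in the heterochiral diastereomer, to be removed at the silyl-protected diester stage.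

**Step 1**
Reactants: 1 1,4-dibromo-2,5-dimethoxybenzene; 2 4-hydroxyphenylboronic acid (2.4 equiv)
Product: 3 2',5'-dimethoxy-[1,1':4',1''-terphenyl]-4,4''-diol
Conditions: Pd(PPh3)4 (5 mol %), Na2CO3, 1,4-dioxane/H2O, 90 °C
Reagents that add atoms: none
Why: Double Suzuki–Miyaura cross-coupling, in which zerovalent palladium inserts into each aryl C–Br bond and the carbonate-activated boronic acid transfers its aryl group, should tolerate the free phenols and creates no stereocentre.

**Step 2**
Reactants: 3 2',5'-dimethoxy-[1,1':4',1''-terphenyl]-4,4''-diol
Product: 4 2',5'-dimethoxy-[1,1':4',1''-terphenyl]-4,4''-diyl diacetate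
Conditions: Ac2O, pyridine, CH2Cl2, rt
Reagents that add atoms: acetic anhydride CC(=O)OC(C)=O
Why: Pyridine-promoted O-acetylation of phenols is routine, and the acetates lower the electron density of the outer rings so that the oxidant of step 3 and the bromine of step 4 act on the central ring only.

**Step 3**
Reactants: 4 2',5'-dimethoxy-[1,1':4',1''-terphenyl]-4,4''-diyl diacetate
Product: 5 2,5-bis(4-acetoxyphenyl)-1,4-benzoquinone
Conditions: (NH4)2Ce(NO3)6 (2.5 equiv), MeCN/CH2Cl2/H2O, 0 °C to rt
Reagents that add atoms: water O
Why: Oxidative demethylation of a hydroquinone dimethyl ether by tetravalent cerium: two one-electron oxidations of the central ring, the most electron-rich of the three, let water add at the two methoxy-bearing carbons and methanol leave, while the aryl acetates survive the short exposure to the acidic medium.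

**Step 4**
Reactants: 5 2,5-bis(4-acetoxyphenyl)-1,4-benzoquinone
Product: 6 2,5-dibromo-3,6-bis(4-acetoxyphenyl)-1,4-benzoquinone
Conditions: Br2 (3 equiv), NaOAc, AcOH, 60 °C
Reagents that add atoms: bromine BrBr
Why: Net vinylic C–H bromination of a quinone by addition–elimination: Br2 adds across each aryl-substituted C=C and acetate removes the proton α to the carbonyl with E1cB loss of the β-bromide, while the acetoxy and quinonyl substituents keep the outer rings inert to electrophilic substitution and the acetic acid medium makes any acyl exchange degenerate.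

**Step 5**
Reactants: 6 2,5-dibromo-3,6-bis(4-acetoxyphenyl)-1,4-benzoquinone
Product: 8 atromentin (2,5-dihydroxy-3,6-bis(4-hydroxyphenyl)-1,4-benzoquinone), via tetrasodium atromentinate 7 (not isolated)
Conditions: NaOH (1 M aq., 10 equiv), MeOH, N2, 0 °C to rt; then 2 M HCl, 0 °C, filtration
Reagents that add atoms: sodium hydroxide [Na+].[OH-]
Why: Hydroxide attacks C2 and then C5, the two brominated carbons that terminate the Br–C2=C3–C4=O and Br–C5=C6–C1=O enone units, and each Michael-type adduct collapses with loss of bromide, that is, a vinylogous nucleophilic acyl substitution. The closest known reaction type is the alkaline hydrolysis of 2,5-dihalo- and tetrahalo-1,4-benzoquinones to 2,5-dihydroxyquinones, as in the conversion of chloranil into chloranilic acid. No ring is closed and no stereocentre is created; two ring C–O bonds are formed. Site selectivity needs nothing beyond the placement of the bromines, the only leaving groups on the ring, and because the two enone halves are joined only through the C1–C2 and C4–C5 single bonds, the anion left by the first exchange does not switch off the second. Selectivity against benzilic-type ring contraction and oxidative cleavage rests on the product, whose twofold vinylogous carboxylate repels more hydroxide, and on cold, dilute, oxygen-free base; any competing methoxide gives a vinylogous methyl ester that hydroxide converts into the same dianion. The aryl acetates are saponified at the same time, so acidification of salt 7 should precipitate 8 free of protecting groups.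

**Step 6**
Reactants: 8 atromentin
Product: 10 2,5-dihydroxy-3,6-bis[4-(tert-butyldimethylsilyloxy)phenyl]-1,4-benzoquinone, via tetrakis-O-TBS atromentin 9 (not isolated)
Conditions: TBSCl (5 equiv), imidazole (10 equiv), DMF, rt; then AcOH/THF/H2O, rt
Reagents that add atoms: tert-butyldimethylsilyl chloride CC(C)(C)[Si](C)(C)Cl
Why: Exhaustive silylation followed by selective hydrolysis, as practised with hydroxy acids: the two quinone O–Si bonds are vinylogous silyl esters and fall off in aqueous acetic acid, the aryl TBS ethers persist, and the product gains the solubility in CH2Cl2 that atromentin lacks.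

**Step 7**
Reactants: 11 (E)-but-2-en-1-ol
Product: 12 [(2S,3S)-3-methyloxiran-2-yl]methanol
Conditions: Ti(OiPr)4 (5 mol %), L-(+)-diisopropyl tartrate (6 mol %), t-BuOOH (anhydrous, in decane), 4 Å molecular sieves, CH2Cl2, −20 °C; non-aqueous work-up, distillation
Reagents that add atoms: tert-butyl hydroperoxide CC(C)(C)OO
Why: Sharpless asymmetric epoxidation: within the titanium–(R,R)-tartrate complex the bound allylic alkoxide receives the peroxide oxygen on one enantiotopic face only, which for an E-allylic alcohol with the L-(+)-tartrate sets C2 and C3 both as S, and the concerted syn transfer turns the E-alkene into the trans-oxirane.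

**Step 8**
Reactants: 12 [(2S,3S)-3-methyloxiran-2-yl]methanol
Product: 13 (2R,3S)-3-methyloxirane-2-carbaldehyde
Conditions: Dess–Martin periodinane, CH2Cl2, 0 °C to rt; pentane, filtration through basic alumina, careful concentration at 0 °C, used as a solution
Reagents that add atoms: none
Why: Dess–Martin oxidation stops at the aldehyde under nearly neutral conditions, leaves the oxirane alone and should not epimerise the α-carbon because enolisation at an oxirane carbon is disfavoured by strain; the descriptor there changes from S to R only through the change in substituent priority.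

**Step 9**
Reactants: 13 (2R,3S)-3-methyloxirane-2-carbaldehyde
Product: 14 methyl (2Z,4S,5S)-4,5-epoxyhex-2-enoate
Conditions: (CF3CH2O)2P(O)CH2CO2Me, KN(SiMe3)2, 18-crown-6, THF, −78 °C
Reagents that add atoms: methyl bis(2,2,2-trifluoroethyl)phosphonoacetate COC(=O)CP(=O)(OCC(F)(F)F)OCC(F)(F)F
Why: Still–Gennari variant of the Horner–Wadsworth–Emmons olefination: the electron-poor phosphonate makes elimination from the kinetically formed adduct faster than its reversal, which should give the Z-enoate, and at −78 °C both oxirane stereocentres stay as set in step 7.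

**Step 10**
Reactants: 14 methyl (2Z,4S,5S)-4,5-epoxyhex-2-enoate
Product: 15 potassium (2Z,4S,5S)-4,5-epoxyhex-2-enoate
Conditions: KOSiMe3 (0.98 equiv), Et2O, 0 °C to rt; filtration under N2
Reagents that add atoms: potassium trimethylsilanolate C[Si](C)(C)[O-].[K+]
Why: Anhydrous methyl ester cleavage by a silanolate delivers the carboxylate directly as its potassium salt, so the free Z-acid, whose carboxyl group is held next to the oxirane and would lactonise once the oxirane is protonated, is never generated, while the alkene geometry and stereocentres are not touched.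

**Step 11**
Reactants: 10 2,5-dihydroxy-3,6-bis[4-(tert-butyldimethylsilyloxy)phenyl]-1,4-benzoquinone; 15 potassium (2Z,4S,5S)-4,5-epoxyhex-2-enoate (2.4 equiv)
Product: 17 2,5-bis{[(2Z,4S,5S)-4,5-epoxyhex-2-enoyl]oxy}-3,6-bis[4-(tert-butyldimethylsilyloxy)phenyl]-1,4-benzoquinone, via O-acylisourea 16 (not isolated)
Conditions: 15, N-ethyl-N'-(3-dimethylaminopropyl)carbodiimide hydrochloride (EDC·HCl, 2.5 equiv), CH2Cl2/DMF 10:1, −15 °C, 20 min; then 10, −15 to 0 °C
Reagents that add atoms: none
Why: Carbodiimide-mediated dehydrative acylation: the hydrochloride supplies just the proton needed to turn 15 into 16 without a reservoir of free acid, and the enolic hydroxyls of 10, vinylogous carboxylic acids ionised by the dimethylamino group of the reagent, attack 16 as the second acid does in anhydride formation, so no 4-dimethylaminopyridine, which could isomerise the Z-enoate by conjugate addition, is needed, the phenols are blocked and the stereocentres are not involved.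

**Step 12**
Reactants: 17 the bis-TBS diester of step 11
Product: 18 target, 2,5-bis{[(2Z,4S,5S)-4,5-epoxyhex-2-enoyl]oxy}-3,6-bis(4-hydroxyphenyl)-1,4-benzoquinone
Conditions: Et3N·3HF, THF, 0 °C to rt; pH 6 phosphate buffer
Reagents that add atoms: none
Why: Fluoride-induced cleavage of aryl silyl ethers, helped here by the para quinonyl acceptor on the departing phenoxide; the nearly neutral and weakly nucleophilic amine–HF complex should spare the oxiranes (whose ionisation the enoate disfavours), the Z-enoates and the acyloxyquinone esters.

**Compound list**

1 | 1,4-dibromo-2,5-dimethoxybenzene | COc1cc(Br)c(OC)cc1Br | starting material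
2 | 4-hydroxyphenylboronic acid | OB(O)c1ccc(O)cc1 | starting material
3 | 2',5'-dimethoxy-[1,1':4',1''-terphenyl]-4,4''-diol | COc1cc(-c2ccc(O)cc2)c(OC)cc1-c1ccc(O)cc1 | intermediate
4 | 2',5'-dimethoxy-[1,1':4',1''-terphenyl]-4,4''-diyl diacetate | COc1cc(-c2ccc(OC(C)=O)cc2)c(OC)cc1-c1ccc(OC(C)=O)cc1 | intermediate
5 | 2,5-bis(4-acetoxyphenyl)-1,4-benzoquinone | O=C1C=C(c2ccc(OC(C)=O)cc2)C(=O)C=C1c1ccc(OC(C)=O)cc1 | intermediate
6 | 2,5-dibromo-3,6-bis(4-acetoxyphenyl)-1,4-benzoquinone | O=C1C(Br)=C(c2ccc(OC(C)=O)cc2)C(=O)C(Br)=C1c1ccc(OC(C)=O)cc1 | intermediate
7 | tetrasodium atromentinate | [Na+].[Na+].[Na+].[Na+].O=C1C([O-])=C(c2ccc([O-])cc2)C(=O)C([O-])=C1c1ccc([O-])cc1 | intermediate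
8 | atromentin | O=C1C(O)=C(c2ccc(O)cc2)C(=O)C(O)=C1c1ccc(O)cc1 | intermediate
9 | tetrakis-O-TBS atromentin | O=C1C(O[Si](C)(C)C(C)(C)C)=C(c2ccc(O[Si](C)(C)C(C)(C)C)cc2)C(=O)C(O[Si](C)(C)C(C)(C)C)=C1c1ccc(O[Si](C)(C)C(C)(C)C)cc1 | intermediate
10 | 2,5-dihydroxy-3,6-bis[4-(tert-butyldimethylsilyloxy)phenyl]-1,4-benzoquinone | O=C1C(O)=C(c2ccc(O[Si](C)(C)C(C)(C)C)cc2)C(=O)C(O)=C1c1ccc(O[Si](C)(C)C(C)(C)C)cc1 | intermediate
11 | (E)-but-2-en-1-ol | C/C=C/CO | starting material
12 | [(2S,3S)-3-methyloxiran-2-yl]methanol | C[C@@H]1O[C@H]1CO | intermediate
13 | (2R,3S)-3-methyloxirane-2-carbaldehyde | C[C@@H]1O[C@H]1C=O | intermediate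
14 | methyl (2Z,4S,5S)-4,5-epoxyhex-2-enoate | C[C@@H]1O[C@H]1/C=C\C(=O)OC | intermediate
15 | potassium (2Z,4S,5S)-4,5-epoxyhex-2-enoate | C[C@@H]1O[C@H]1/C=C\C(=O)[O-].[K+] | intermediate
16 | O-[(2Z,4S,5S)-4,5-epoxyhex-2-enoyl]-N-ethyl-N'-(3-dimethylaminopropyl)isourea | C[C@@H]1O[C@H]1/C=C\C(=O)OC(NCC)=NCCCN(C)C | intermediate
17 | 2,5-bis{[(2Z,4S,5S)-4,5-epoxyhex-2-enoyl]oxy}-3,6-bis[4-(tert-butyldimethylsilyloxy)phenyl]-1,4-benzoquinone | C[C@@H]1O[C@H]1/C=C\C(=O)OC1=C(c2ccc(O[Si](C)(C)C(C)(C)C)cc2)C(=O)C(OC(=O)/C=C\[C@@H]2O[C@H]2C)=C(c2ccc(O[Si](C)(C)C(C)(C)C)cc2)C1=O | intermediate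
18 | 2,5-bis{[(2Z,4S,5S)-4,5-epoxyhex-2-enoyl]oxy}-3,6-bis(4-hydroxyphenyl)-1,4-benzoquinone | C[C@@H]1O[C@H]1/C=C\C(=O)OC1=C(c2ccc(O)cc2)C(=O)C(OC(=O)/C=C\[C@@H]2O[C@H]2C)=C(c2ccc(O)cc2)C1=O | target

**Step count**

Total step count: 12.
Longest linear sequence: 8 steps (steps 1–6, 11, 12). The side-chain branch (steps 7–10) joins at step 11.

**Steps most likely to fail**

**Step 11.** Acyl transfer to the delocalised, weakly nucleophilic enolate oxygens may be slow. The activated acyl unit could then be lost by O-to-N rearrangement, by Z-to-E isomerisation, or by attack of a transiently freed carboxyl group on its own oxirane. The second acylation may also lag behind the first.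

The fallback separates activation from acyl transfer. It sets out from 15 and 10 and comes back at 17. Salt 15 is suspended in CH2Cl2 at −20 °C and treated with oxalyl chloride. With a carboxylate salt this forms no HCl, and it should give (2Z,4S,5S)-4,5-epoxyhex-2-enoyl chloride F1. The cold solution is then added to 10 and Et3N (2.2 equiv) in CH2Cl2 at −40 °C. This is the classical acid chloride acylation of a hydroxyquinone and gives 17.

**Step 12.** During desilylation the vinylogous anhydride esters may be cleaved by fluoride, or acyl groups may be passed on to the liberated phenoxide. The oxiranes may also be opened by HF.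

The fallback drops the silyl groups altogether. It sets out from 8 and comes back at 18. Salt 15 (2.1 equiv) is pre-activated with EDC·HCl to 16 and added to 8 in DMF/THF at −10 °C, without added base or acyl-transfer catalyst. Only the enolic hydroxyls, several pKa units more acidic than the phenols, are then ionised and compete for 16. This fallback makes no new compound (F0).

**Step 5.** In alkali the quinone may undergo benzilic-type ring contraction or oxidative breakdown faster than the second bromide is exchanged, or the exchange may stall after one substitution.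

The fallback keeps the bromide-to-oxygen exchange but brings the oxygen in as methoxide and unmasks it without alkali. It sets out from 6 and comes back at 8. NaOMe in dry MeOH at 0 °C exchanges both bromides and transesterifies the acetates. After neutralisation this gives 2,5-dimethoxy-3,6-bis(4-hydroxyphenyl)-1,4-benzoquinone F2. Hydrolysis of its two vinylogous methyl esters with aqueous H2SO4 in acetic acid at 80 °C then gives 8.

**Further compounds**

F1 | step 11 | (2Z,4S,5S)-4,5-epoxyhex-2-enoyl chloride | C[C@@H]1O[C@H]1/C=C\C(=O)Cl
F0 | step 12 | none | none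
F2 | step 5 | 2,5-dimethoxy-3,6-bis(4-hydroxyphenyl)-1,4-benzoquinone | COC1=C(c2ccc(O)cc2)C(=O)C(OC)=C(c2ccc(O)cc2)C1=O
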